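**Retrosynthetic overview**
- The target is reached from its ring-B isopropyl ether by selective de-isopropylation, after the ring-A phenol has been capped as the methyl ether.
- All four C–Br bonds are cut in one operation, leading back to a bromine-free diaryl ether with a free phenol on ring A and OiPr/OMe flanking the bridging oxygen on ring B.
- The strategy rests on this feature: the brominated carbons (C2 and C4 of ring A; C3' and C5' of ring B) are each ortho or para to a non-bridging oxygen (O on C1; O on C2' and C6') and meta to the bridging oxygen (C6–O–C1').
- The diaryl ether C–O bond is made first, by SNAr of 2-(benzyloxy)phenol on 2-fluoro-3-methoxybenzaldehyde; the formyl group then becomes the ring-B oxygen by Baeyer–Villiger oxidation.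
- No ring is formed in the route; both benzene rings are purchased.

Key step: step 5

Remark: the target has no stereocentre and the diaryl ether axis rotates freely, so it is achiral and no stereocontrol is required.

Ring numbering used below: ring A has C1 (OH, later OMe), C2 and C4 (Br), and C6 (bridging O). Ring B has C1' (bridging O), C2' (OiPr, later OH), C3' and C5' (Br), and C6' (OMe).

**Step 1**
Reactants: 1 2-fluoro-3-methoxybenzaldehyde; 2 2-(benzyloxy)phenol
Product: 3 2-[2-(benzyloxy)phenoxy]-3-methoxybenzaldehyde
Conditions: K2CO3, DMAc, 130 °C, N2
Reagents that add atoms: none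
Why: Nucleophilic aromatic substitution (addition–elimination), in which the ortho formyl group stabilises the Meisenheimer adduct and fluoride is the preferred leaving group, so the phenoxide of 2 should displace it despite the flanking methoxy group.

**Step 2**
Reactants: 3 2-[2-(benzyloxy)phenoxy]-3-methoxybenzaldehyde
Product: 5 2-[2-(benzyloxy)phenoxy]-3-methoxyphenol, via aryl formate 4 (not isolated)
Conditions: mCPBA, CH2Cl2, 0 °C → rt; then K2CO3, MeOH, rt
Reagents that add atoms: m-chloroperoxybenzoic acid (mCPBA), OOC(=O)c1cccc(Cl)c1
Why: Baeyer–Villiger (Dakin-type) oxidation, in which the electron-rich aryl group with an ortho aryloxy donor should migrate in the Criegee adduct in preference to hydride, and the resulting formate is cleaved by mild methanolysis while the benzyl and diaryl ethers are inert.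

**Step 3**
Reactants: 5 2-[2-(benzyloxy)phenoxy]-3-methoxyphenol
Product: 6 1-(benzyloxy)-2-(2-isopropoxy-6-methoxyphenoxy)benzene
Conditions: 2-bromopropane, K2CO3, DMF, 60 °C
Reagents that add atoms: 2-bromopropane, CC(C)Br
Why: Williamson ether synthesis of a phenoxide with a secondary bromide in a dipolar aprotic solvent, where excess volatile halide compensates for loss to E2 elimination.

**Step 4**
Reactants: 6 1-(benzyloxy)-2-(2-isopropoxy-6-methoxyphenoxy)benzene
Product: 7 2-(2-isopropoxy-6-methoxyphenoxy)phenol
Conditions: H2 (1 atm), 10% Pd/C, EtOAc–EtOH, rt
Reagents that add atoms: none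
Why: Catalytic hydrogenolysis of the benzylic C–O bond, done while no halogen is present, so that the alkyl aryl and diaryl ethers are untouched and only the ring-A phenol is released.

**Step 5**
Reactants: 7 2-(2-isopropoxy-6-methoxyphenoxy)phenol
Product: 8 2,4-dibromo-6-(3,5-dibromo-2-isopropoxy-6-methoxyphenoxy)phenol
Conditions: NBS (4.1 equiv, portionwise), MeCN, 0 °C → rt, dark; aq. Na2S2O3 work-up
Reagents that add atoms: N-bromosuccinimide (NBS), O=C1CCC(=O)N1Br
Why: Four successive electrophilic aromatic substitutions through arenium ions, with NBS in acetonitrile as the Br+ donor; the closest known reactions are the 2,4-dibromination of 2-alkoxyphenols and the 4,6-dibromination of 1,3-dialkoxybenzenes with NBS or bromide/oxidant systems. No ring closes and no stereocentre is formed, so the only requirement is regioselectivity and the correct 2 + 2 distribution of bromine over the rings. In ring A the free hydroxyl is the dominant donor and should direct to C4 (para) and C2 (ortho), because the other ortho carbon C6 carries the bridging oxygen and C3/C5 are activated only by the weaker diaryl-ether oxygen; this is why ring A is brominated as the phenol and not as its methyl ether. In ring B, C3' and C5' are each ortho to one alkoxy group and para to the other, whereas C4' is activated only by the twisted bridging oxygen and ends up flanked by two bromines. Each ring is deactivated once it holds two bromines, and any bromodienone formed by ipso attack on the dibromophenol is itself a Br+ donor that passes the halogen on, so four equivalents should be shared correctly; limiting the reagent to about four equivalents at low temperature guards against a fifth bromine at C4'. The medium stays essentially neutral (succinimide is the by-product, not HBr), which should keep the isopropyl ether intact.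

**Step 6**
Reactants: 8 2,4-dibromo-6-(3,5-dibromo-2-isopropoxy-6-methoxyphenoxy)phenol
Product: 9 1,5-dibromo-3-(3,5-dibromo-2-methoxyphenoxy)-2-isopropoxy-4-methoxybenzene
Conditions: MeI, K2CO3, DMF, rt → 40 °C
Reagents that add atoms: iodomethane, CI
Why: Williamson O-methylation, in which the acidic dibromophenol is fully deprotonated by carbonate and the unhindered electrophile should alkylate the phenoxide despite its two ortho substituents.

**Step 7**
Reactants: 9 1,5-dibromo-3-(3,5-dibromo-2-methoxyphenoxy)-2-isopropoxy-4-methoxybenzene
Product: 10 4,6-dibromo-2-(3,5-dibromo-2-methoxyphenoxy)-3-methoxyphenol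
Conditions: BCl3 (1.5 equiv), CH2Cl2, −78 → 0 °C; then aq. NaHCO3
Reagents that add atoms: none
Why: Lewis-acid ether dealkylation, in which BCl3 coordinates the ether oxygen and the secondary isopropyl group is lost with strong SN1 character far faster than a methyl group at low temperature (the known isopropyl-over-methyl selectivity of BCl3), while aryl bromides and the diaryl ether are inert.

**Compound list**
1 | 2-fluoro-3-methoxybenzaldehyde | COc1cccc(C=O)c1F | starting material
2 | 2-(benzyloxy)phenol | Oc1ccccc1OCc1ccccc1 | starting material
3 | 2-[2-(benzyloxy)phenoxy]-3-methoxybenzaldehyde | COc1cccc(C=O)c1Oc1ccccc1OCc1ccccc1 | intermediate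
4 | 2-[2-(benzyloxy)phenoxy]-3-methoxyphenyl formate | COc1cccc(OC=O)c1Oc1ccccc1OCc1ccccc1 | intermediate (not isolated)
5 | 2-[2-(benzyloxy)phenoxy]-3-methoxyphenol | COc1cccc(O)c1Oc1ccccc1OCc1ccccc1 | intermediate
6 | 1-(benzyloxy)-2-(2-isopropoxy-6-methoxyphenoxy)benzene | COc1cccc(OC(C)C)c1Oc1ccccc1OCc1ccccc1 | intermediate
7 | 2-(2-isopropoxy-6-methoxyphenoxy)phenol | COc1cccc(OC(C)C)c1Oc1ccccc1O | intermediate
8 | 2,4-dibromo-6-(3,5-dibromo-2-isopropoxy-6-methoxyphenoxy)phenol | COc1c(Br)cc(Br)c(OC(C)C)c1Oc1cc(Br)cc(Br)c1O | intermediate
9 | 1,5-dibromo-3-(3,5-dibromo-2-methoxyphenoxy)-2-isopropoxy-4-methoxybenzene | COc1c(Br)cc(Br)c(OC(C)C)c1Oc1cc(Br)cc(Br)c1OC | intermediate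
10 | 4,6-dibromo-2-(3,5-dibromo-2-methoxyphenoxy)-3-methoxyphenol | COc1c(Br)cc(Br)cc1Oc1c(O)c(Br)cc(Br)c1OC | target

Total step count: 7
Longest linear sequence: 7 steps (from 1 and 2 to 10)

**Steps most likely to fail**

1. Step 5 (tetrabromination). The fourth substitution, the second bromination of the already monobrominated ring B, should be the slowest. While it lags, the electron-rich dibromophenol of ring A is exposed to excess N-bromo reagent, so oxidative dearomatisation of the phenol or spill-over of bromine onto C4' could give inseparable mixtures of tri-, tetra- and pentabrominated material. The fallback splits the bromination into two ring-selective stages with the phenol capped in between; it sets out from 7 and comes back at 9. Compound 7 is treated with a phenol-selective tribromide salt (benzyltrimethylammonium tribromide, 2 equiv, CH2Cl2–MeOH, CaCO3, rt) to give 2,4-dibromo-6-(2-isopropoxy-6-methoxyphenoxy)phenol F1. Methylation (MeI, K2CO3, DMF) gives 1,5-dibromo-3-(2-isopropoxy-6-methoxyphenoxy)-2-methoxybenzene F2, whose ring A is now a deactivated dibromoanisole that can no longer be oxidised. NBS (2.1 equiv, MeCN, rt) should then brominate only the doubly activated C3' and C5' of ring B, giving 9, which continues with step 7.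

2. Step 7 (selective de-isopropylation). Chemoselectivity of the Lewis-acid dealkylation may be lost: both methyl ethers sit between two ortho substituents, are twisted out of conjugation and are therefore unusually Lewis basic, so demethylation could compete with loss of the isopropyl group. The fallback replaces the isopropyl ether by an acetal that is removed by protic acid instead of a Lewis acid; it sets out from 5 and comes back at the target 10. Compound 5 is protected (MOMCl, iPr2NEt, CH2Cl2) to give 1-(benzyloxy)-2-[2-methoxy-6-(methoxymethoxy)phenoxy]benzene F3. Hydrogenolysis (H2, Pd/C) gives 2-[2-methoxy-6-(methoxymethoxy)phenoxy]phenol F4. Tetrabromination as in step 5 (NBS, 4.1 equiv, MeCN, NaHCO3 buffer) gives 2,4-dibromo-6-[3,5-dibromo-2-methoxy-6-(methoxymethoxy)phenoxy]phenol F5. Methylation (MeI, K2CO3, DMF) gives 1,5-dibromo-3-(3,5-dibromo-2-methoxyphenoxy)-2-methoxy-4-(methoxymethoxy)benzene F6. Dilute HCl in MeOH at rt then removes the acetal without touching any methyl ether, giving 10.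

3. Step 1 (SNAr). Addition–elimination may be sluggish at a fluoride that is activated by only one ortho formyl group and flanked by a methoxy group, and base-mediated degradation of the aldehyde could compete at the temperature required. The fallback makes the same C–O bond by copper catalysis instead of SNAr; it sets out from 2 and comes back at 3. Compound 2 is coupled with commercial 2-bromo-3-methoxybenzaldehyde under Ullmann conditions (CuI, N,N-dimethylglycine, Cs2CO3, dioxane, 100 °C), where the ortho carbonyl group assists the copper step, to give 3 directly; no compound outside the list arises (F0).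

**Further compounds**
F1 | step 5 | 2,4-dibromo-6-(2-isopropoxy-6-methoxyphenoxy)phenol | COc1cccc(OC(C)C)c1Oc1cc(Br)cc(Br)c1O
F2 | step 5 | 1,5-dibromo-3-(2-isopropoxy-6-methoxyphenoxy)-2-methoxybenzene | COc1cccc(OC(C)C)c1Oc1cc(Br)cc(Br)c1OC
F3 | step 7 | 1-(benzyloxy)-2-[2-methoxy-6-(methoxymethoxy)phenoxy]benzene | COCOc1cccc(OC)c1Oc1ccccc1OCc1ccccc1
F4 | step 7 | 2-[2-methoxy-6-(methoxymethoxy)phenoxy]phenol | COCOc1cccc(OC)c1Oc1ccccc1O
F5 | step 7 | 2,4-dibromo-6-[3,5-dibromo-2-methoxy-6-(methoxymethoxy)phenoxy]phenol | COCOc1c(Br)cc(Br)c(OC)c1Oc1cc(Br)cc(Br)c1O
F6 | step 7 | 1,5-dibromo-3-(3,5-dibromo-2-methoxyphenoxy)-2-methoxy-4-(methoxymethoxy)benzene | COCOc1c(Br)cc(Br)c(OC)c1Oc1cc(Br)cc(Br)c1OC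
F0 | step 1 | none | none
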